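The data are simulated for an exercise, noise included.

You read south at 2.0 h, and Tuesday's run has the same charge and loading in the same kind of closed flask, so its last reading, 60.5% at 120 min, already stands for south.

| flask | D | J | remark | time |
|---|---|---|---|---|
| Tuesday's | 33 mM | 0.01 mol% | run made earlier |  |
| Monday's | 16 mM | 0.01 mol% | run made earlier |  |
| Thursday's | 25 mM | 0.01 mol% | run made earlier |  |
| Wednesday's | 33 mM | 0.02 mol% | run made earlier |  |
| north | 33 mM | 0.01 mol% | one stirred flow tank at steady state, fed with the mixture as stated, mean residence time 6.00 h |  |
| south | 33 mM | 0.01 mol% | everything together in a closed stirred flask, run for 2.0 h | 2.0 h |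
| north-east | 33 mM | 0.01 mol% | one stirred flow tank at steady state, fed with the mixture as stated, mean residence time 2.0 h |  |
| south-west | 33 mM (fed, over 1.60 h) | 0.01 mol% | all but D at the start; D goes in evenly over 1.60 h, the run ends at 2.0 h | 2.0 h |

- Tuesday's (time / min: G / %): 10.0: 54.3; 30.0: 71.9; 60.0: 73.0; 80.0: 70.0; 120: 60.5
- Monday's (time / min: G / %): 15.0: 57.0; 30.0: 70.4; 40.0: 74.9; 60.0: 78.5; 80.0: 78.7
- Thursday's (time / min: G / %): 6.00: 37.6; 10.0: 52.3; 20.0: 66.1; 40.0: 74.5; 80.0: 74.2
- Wednesday's (time / min: G / %): 6.00: 58.8; 20.0: 73.7; 30.0: 73.3; 50.0: 65.1; 80.0: 49.5

(readings scatter by 0.3 percentage points)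

- percent here means D units held: one L counts as two
- what is said of G includes L
- the stated concentrations are those of everything mixed, before any reaction; amounts are the same in each set-up
- steps under discussion: D + J -> G + J; D + G <-> L; J + G -> J + E; D -> Z
- the feed brings no volume worth counting
- the earlier runs were made in a closed, stirred flask
- in an amount of G, one L counts as one G

* the set-up with the highest amount of G at the outlet or at the end, in percent of the D put in ("none" if the first two lie within 2 percentage points) (north / south / north-east / south-west / none)
* amount of G at the outlet or at the end, in percent of the D put in, north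
* amount of G at the outlet or at the end, in percent of the D put in, south
* amount of G at the outlet or at the end, in percent of the D put in, north-east
* amount of G at the outlet or at the end, in percent of the D put in, south-west

Run Tuesday's flask slowly, in fractions of the charge. In the first instants J turns D into G: Tuesday's flask holds 54.3% by 10.0 min, a mean making rate over that time of 3.26 h⁻¹. In the middle the reading barely moves, 71.9% at 30.0 min and 73.0% at 60.0 min, so making and loss about balance. L sits inside these readings, so the curve doesn't show how much G is paired.

Then G falls, and Wednesday's run shows how fast. With twice the J on the same D, it reads 73.3% at 30.0 min, matching Tuesday's 73.0% at 60.0 min. At this charge, then, time counts multiplied by the loading. Wednesday's last two readings therefore lie at 100 min and 160 min on Tuesday's clock. Read with their scatter, they give the fade rate, the fraction of G lost per hour late in the run at a loading of 0.01 mol%: 0.274 h⁻¹, far slower than the early making. J comes out of its step as it went in, so I treat this as a pseudo-first-order loss.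

So the age of G counts. In south-west, D enters evenly, and at the end the mean time since a portion entered is 1.20 h, shorter than south's 2.0 h. Averaging Tuesday's readings from 30.0 min on, I expect about 68.8% for south-west. The tanks hold G of every age; north's mean age of 6.00 h is older than south's, so I put north last, and north-east, with a mean age equal to south's, no higher than south.

The forecast gives north 38.5%, south 60.5%, north-east 58% and south-west 70%, with south-west best, noting that “the decay is J-driven”.

The flask gives north 33.6%, south 60.1%, north-east 54.3% and south-west 67.8%, so south-west leads.

    D + J → G + J, rate k1*[D]*[J]/(1 + ([D]/Km1)) (7.40 mM, k = 1.30 × 10⁵ M⁻¹ min⁻¹)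
    D + G ⇌ L, settled at all times (K = 910 M⁻¹)
    J + G → J + E (k = 1800 M⁻¹ min⁻¹)
    D → Z (k = 1.10 × 10⁻⁴ min⁻¹)

At the end, E holds 18.3% of the charge in south-west against 36.7% in south. Let south's 60.1% fade at 0.274 h⁻¹ for a further 1.00 h, and you reckon 45.7%; the same flask read at 3.0 h holds 44.6%.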